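The route rests on cutting the C12–C15 bond of the γ-butyrolactone (ring O–C13–C12–C15–C14), which is joined to side-chain carbon C11 only through its β-carbon C12. In the synthetic direction the C13 alcohol is esterified as a diazoacetate, and a chiral dirhodium carboxamidate then delivers the carbene carbon into one of the two C12–H bonds, so the lactone ring and the C12 centre arise together. The substrate is an open 2-substituted butane-1,4-diol unit on the cis-fused hydroazulene, with a silyl ether at C16 and C11 already configured. The bicycle comes from an allylsilane–ketone cyclisation, and the C1–C11 bond from a tertiary radical addition to a chiral butenolide.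

Key step: step 14

Labels: the bicycle carries azulene locants (C1–C8a); the side chain is C11 (CH on C1), C16 (its CH2O), C12 (lactone β-carbon), C13 (lactone OCH2), C14 (C=O) and C15 (α-carbon). Az = (1R,3aR,8aS)-1,4,4-trimethyl-8-methylidenedecahydroazulen-1-yl.

Assumption: cycloheptane-1,3-dione 1, bromoketal 9 and the d-menthol-derived butenolide 18 are purchased; the ligand hand in step 4 is the one that gives the 3R centre.

Step 1
Reactants: 1 cycloheptane-1,3-dione
Product: 2 3-ethoxycyclohept-2-en-1-one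
Conditions: EtOH, p-TsOH (cat.), toluene, reflux, Dean–Stark
Reagents that add atoms: ethanol, CCO
Why: Acid-catalysed vinylogous ester formation from the enolised 1,3-diketone, driven by azeotropic removal of water, prepares the ring for Stork–Danheiser chemistry and creates no stereocentre.

Step 2
Reactants: 2 3-ethoxycyclohept-2-en-1-one
Product: 6 3-ethoxy-7,7-dimethylcyclohept-2-en-1-one, via lithium dienolate 3 (not isolated), via monomethyl ketone 4 (not isolated), via lithium dienolate 5 (not isolated)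
Conditions: LDA, THF, −78 °C; MeI; then LDA, −78 °C; MeI, −78 → 0 °C
Reagents that add atoms: iodomethane, CI
Why: Kinetic deprotonation of a vinylogous ester occurs at the α′ carbon, so two successive enolate methylations (Stork–Danheiser α′-alkylation) build the gem-dimethyl carbon that becomes C4, and the product has no stereocentre.

Step 3
Reactants: 6 3-ethoxy-7,7-dimethylcyclohept-2-en-1-one
Product: 8 4,4-dimethylcyclohept-2-en-1-one, via allylic alcohol 7 (not isolated)
Conditions: LiAlH4, Et2O, 0 °C; then 1 M HCl, rt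
Reagents that add atoms: water, O
Why: 1,2-Reduction followed by acid hydrolysis of the enol ether and loss of water (Stork–Danheiser carbonyl transposition) places the gem-dimethyl group at the γ-position of the new enone.

Step 4
Reactants: 8 4,4-dimethylcyclohept-2-en-1-one; 9 2-(2-bromoethyl)-2-methyl-1,3-dioxolane
Product: 12 (3R)-4,4-dimethyl-3-[2-(2-methyl-1,3-dioxolan-2-yl)ethyl]cyclohept-1-en-1-yl trifluoromethanesulfonate, via Grignard reagent 10 (not isolated), via magnesium enolate 11 (not isolated)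
Conditions: 9, Mg, THF, rt; then 8, CuBr·SMe2 (5 mol %), (R)-1-[(Sp)-2-(diphenylphosphino)ferrocenyl]ethyldicyclohexylphosphine (6 mol %), t-BuOMe, −78 °C; then N-(5-chloro-2-pyridyl)bis(trifluoromethanesulfonimide), −78 → 0 °C
Reagents that add atoms: N-(5-chloropyridin-2-yl)-1,1,1-trifluoro-N-(trifluoromethylsulfonyl)methanesulfonamide, FC(F)(F)S(=O)(=O)N(c1ccc(Cl)cn1)S(=O)(=O)C(F)(F)F
Why: Copper-catalysed asymmetric conjugate addition of a Grignard reagent sets C3a (3R) under control of the chiral diphosphine, and triflation of the regiodefined magnesium enolate fixes the enol triflate on the C8a side.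

Step 5
Reactants: 12 (3R)-4,4-dimethyl-3-[2-(2-methyl-1,3-dioxolan-2-yl)ethyl]cyclohept-1-en-1-yl trifluoromethanesulfonate
Product: 13 trimethyl({(3R)-4,4-dimethyl-3-[2-(2-methyl-1,3-dioxolan-2-yl)ethyl]cyclohept-1-en-1-yl}methyl)silane
Conditions: Me3SiCH2MgCl, Pd(PPh3)4 (5 mol %), Et2O, 0 °C → rt
Reagents that add atoms: (trimethylsilyl)methylmagnesium chloride, C[Si](C)(C)C[Mg]Cl
Why: Kumada cross-coupling of an enol triflate with the silylmethyl Grignard reagent is the standard route to a 2-substituted allylsilane and leaves the ketal and C3a untouched.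

Step 6
Reactants: 13 trimethyl({(3R)-4,4-dimethyl-3-[2-(2-methyl-1,3-dioxolan-2-yl)ethyl]cyclohept-1-en-1-yl}methyl)silane
Product: 14 4-[(1R)-7,7-dimethyl-3-[(trimethylsilyl)methyl]cyclohept-2-en-1-yl]butan-2-one
Conditions: PPTS (cat.), acetone/H2O, 50 °C
Reagents that add atoms: water, O
Why: Mild acid-catalysed ketal hydrolysis frees the methyl ketone, the pyridinium acid being too weak to protodesilylate the allylsilane.

Step 7
Reactants: 14 4-[(1R)-7,7-dimethyl-3-[(trimethylsilyl)methyl]cyclohept-2-en-1-yl]butan-2-one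
Product: 15 (1R,3aR,8aS)-1,4,4-trimethyl-8-methylidenedecahydroazulen-1-ol
Conditions: TiCl4, CH2Cl2, −78 °C; aq. NaHCO3
Reagents that add atoms: none
Why: In this intramolecular Hosomi–Sakurai allylation the allylsilane γ-carbon C8a attacks the activated ketone, which forms C8a–C1, moves the alkene to the exocyclic C8 position and gives the cis fusion because the two-carbon tether on C3a reaches only one face of C8a; either C1 epimer is usable because that centre is erased in step 9.

Step 8
Reactants: 15 (1R,3aR,8aS)-1,4,4-trimethyl-8-methylidenedecahydroazulen-1-ol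
Product: 17 cesium 2-oxo-2-{[(1R,3aR,8aS)-1,4,4-trimethyl-8-methylidenedecahydroazulen-1-yl]oxy}acetate, via methyl oxalate 16 (not isolated)
Conditions: ClC(O)CO2Me, Et3N, DMAP (cat.), CH2Cl2, 0 °C → rt; then 1 M aq. CsOH, THF, rt
Reagents that add atoms: methyl chlorooxoacetate, COC(=O)C(Cl)=O; cesium hydroxide, [Cs+].[OH-]
Why: Acylation of the tertiary alcohol and selective saponification of the unhindered methyl ester give the cesium alkyl oxalate, an established precursor of tertiary radicals.

Step 9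
Reactants: 17 cesium 2-oxo-2-{[(1R,3aR,8aS)-1,4,4-trimethyl-8-methylidenedecahydroazulen-1-yl]oxy}acetate; 18 (5S)-5-{[(1S,2R,5S)-5-methyl-2-(propan-2-yl)cyclohexyl]oxy}furan-2(5H)-one
Product: 19 (4R,5S)-4-Az-5-{[(1S,2R,5S)-5-methyl-2-(propan-2-yl)cyclohexyl]oxy}oxolan-2-one
Conditions: Ir[dF(CF3)ppy]2(dtbbpy)PF6 (1 mol %), H2O (10 equiv), DME/DMF 3:1, blue LEDs, 60 °C
Reagents that add atoms: none
Why: Photoredox oxidation of the oxalate releases two CO2 and the tertiary C1 radical, which adds to the butenolide β-carbon (Giese reaction) from the convex face of the cis-fused bicycle, setting C1, and anti to the menthyloxy group, setting C11.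

Step 10
Reactants: 19 (4R,5S)-4-Az-5-{[(1S,2R,5S)-5-methyl-2-(propan-2-yl)cyclohexyl]oxy}oxolan-2-one
Product: 20 (2R)-2-Az-butane-1,4-diol
Conditions: LiAlH4, THF, 0 °C → rt
Reagents that add atoms: none
Why: Hydride reduction of the lactone acetal converts both carbonyl-level carbons (C13 and C16) into primary alcohols with release of menthol and does not touch C11 or the alkene.

Step 11
Reactants: 20 (2R)-2-Az-butane-1,4-diol; 21 bromoacetyl bromide
Product: 22 (3R)-3-Az-4-hydroxybutyl 2-bromoacetate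
Conditions: BrCH2COBr (1.05 equiv), 2,4,6-collidine, CH2Cl2, −78 °C
Reagents that add atoms: none
Why: In this sterically controlled monoacylation the unhindered C13 hydroxyl should react well ahead of the C16 hydroxyl, which is flanked by C11 and the quaternary C1.

Step 12
Reactants: 22 (3R)-3-Az-4-hydroxybutyl 2-bromoacetate
Product: 23 (3R)-3-Az-4-[(tert-butyldimethylsilyl)oxy]butyl 2-bromoacetate
Conditions: TBSOTf, 2,6-lutidine, CH2Cl2, −78 → 0 °C
Reagents that add atoms: tert-butyldimethylsilyl trifluoromethanesulfonate, CC(C)(C)[Si](C)(C)OS(=O)(=O)C(F)(F)F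
Why: Silylation with a silyl triflate and a hindered base protects the hindered C16 alcohol quickly and, unlike imidazole conditions, does not displace the bromide.

Step 13
Reactants: 23 (3R)-3-Az-4-[(tert-butyldimethylsilyl)oxy]butyl 2-bromoacetate
Product: 24 (3R)-3-Az-4-[(tert-butyldimethylsilyl)oxy]butyl 2-diazoacetate
Conditions: TsNHNHTs, DBU, THF, 0 °C
Reagents that add atoms: N,N′-bis(p-toluenesulfonyl)hydrazine, Cc1ccc(cc1)S(=O)(=O)NNS(=O)(=O)c1ccc(C)cc1
Why: In the Fukuyama diazoacetate synthesis the bromoacetate alkylates ditosylhydrazine and base-induced loss of two sulfinate ions gives the diazo ester under conditions that spare the silyl ether and the alkene.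

Step 14
Reactants: 24 (3R)-3-Az-4-[(tert-butyldimethylsilyl)oxy]butyl 2-diazoacetate
Product: 25 (4R)-4-{(1R)-1-Az-2-[(tert-butyldimethylsilyl)oxy]ethyl}oxolan-2-one
Conditions: Rh2(4S-MPPIM)4 [dirhodium tetrakis(methyl (4S)-2-oxo-1-(3-phenylpropanoyl)imidazolidine-4-carboxylate)] (1 mol %), CH2Cl2, reflux, 24 added over 6 h
Reagents that add atoms: none
Why: The catalyst, in which both rhodium atoms are divalent, expels N2 from the diazo ester, and the resulting metal carbene at C15 attacks a C12–H bond in one concerted three-centre event, so C12–C15 forms with retention at C12. The closest known reaction type is the intramolecular C–H insertion of 3-substituted propyl diazoacetates under chiral dirhodium carboxamidate catalysis, which gives β-substituted γ-butyrolactones. The single ring closes in the 1,5 sense: the carbene carbon bonds to the carbon β to the ester oxygen, giving the five-membered ring O–C13–C12–C15–C14. The new centre C12 is controlled by the chiral ligand pocket, which distinguishes the two diastereotopic C12 hydrogens; the (4S) catalyst is chosen because, by analogy with 3-arylpropyl esters, it should deliver the (4R) lactone, and the large C11 substituent is expected to reinforce this by pointing away from the ligands. The step needs γ-lactone formation to win over insertion at C13–H (β-lactone), insertion at the tertiary C11–H (δ-lactone) and carbene dimerisation; amide-type ligands favour the five-ring transition state, C11–H is shielded by the quaternary C1 and the silyloxymethyl group, and slow addition keeps the diazo ester dilute. The exocyclic C8 alkene would have to close a strained medium ring to be cyclopropanated, so it should stay intact.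

Step 15
Reactants: 25 (4R)-4-{(1R)-1-Az-2-[(tert-butyldimethylsilyl)oxy]ethyl}oxolan-2-one
Product: 27 (3S,4R)-4-{(1R)-1-Az-2-[(tert-butyldimethylsilyl)oxy]ethyl}-3-hydroxyoxolan-2-one, via sodium enolate 26 (not isolated)
Conditions: NaHMDS, THF, −78 °C; then 2-(phenylsulfonyl)-3-phenyloxaziridine, −78 °C; AcOH
Reagents that add atoms: 2-(benzenesulfonyl)-3-phenyloxaziridine, O=S(=O)(c1ccccc1)N1OC1c1ccccc1
Why: In the Davis enolate hydroxylation the oxaziridine transfers oxygen to C15 on the face opposite the bulky C12 substituent, which gives the 3,4-trans hydroxy lactone (3S).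

Step 16
Reactants: 27 (3S,4R)-4-{(1R)-1-Az-2-[(tert-butyldimethylsilyl)oxy]ethyl}-3-hydroxyoxolan-2-one
Product: 28 (3S,4R)-4-[(1R)-1-Az-2-hydroxyethyl]-3-hydroxyoxolan-2-one
Conditions: HF·pyridine, pyridine, THF, 0 °C → rt
Reagents that add atoms: none
Why: Buffered, non-basic fluoride cleavage of the silyl ether frees the C16 alcohol without epimerising C15 or opening the lactone.

Step 17
Reactants: 28 (3S,4R)-4-[(1R)-1-Az-2-hydroxyethyl]-3-hydroxyoxolan-2-one
Product: 29 (3S,4R)-4-[(1R)-2-acetoxy-1-Az-ethyl]-2-oxooxolan-3-yl acetate (CNP0234964.1)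
Conditions: Ac2O, pyridine, DMAP (cat.), CH2Cl2, rt
Reagents that add atoms: acetic anhydride, CC(=O)OC(C)=O
Why: DMAP-catalysed acetylation esterifies the C15 and C16 hydroxyls together and creates no new stereocentre.

Compound list
1 | cycloheptane-1,3-dione | O=C1CCCCC(=O)C1 | starting material
2 | 3-ethoxycyclohept-2-en-1-one | CCOC1=CC(=O)CCCC1 | intermediate
3 | lithium 3-ethoxycyclohepta-1(7),2-dien-1-olate | [Li]OC1=CCCCC(OCC)=C1 | intermediate
4 | 3-ethoxy-7-methylcyclohept-2-en-1-one (racemic) | CCOC1=CC(=O)C(C)CCC1 | intermediate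
5 | lithium 3-ethoxy-7-methylcyclohepta-1(7),2-dien-1-olate | [Li]OC1=C(C)CCCC(OCC)=C1 | intermediate
6 | 3-ethoxy-7,7-dimethylcyclohept-2-en-1-one | CCOC1=CC(=O)C(C)(C)CCC1 | intermediate
7 | 3-ethoxy-7,7-dimethylcyclohept-2-en-1-ol (racemic) | CCOC1=CC(O)C(C)(C)CCC1 | intermediate
8 | 4,4-dimethylcyclohept-2-en-1-one | O=C1C=CC(C)(C)CCC1 | intermediate
9 | 2-(2-bromoethyl)-2-methyl-1,3-dioxolane | CC1(CCBr)OCCO1 | starting material
10 | [2-(2-methyl-1,3-dioxolan-2-yl)ethyl]magnesium bromide | CC1(CC[Mg]Br)OCCO1 | intermediate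
11 | bromomagnesium (3R)-4,4-dimethyl-3-[2-(2-methyl-1,3-dioxolan-2-yl)ethyl]cyclohept-1-en-1-olate | Br[Mg]OC1=C[C@@H](CCC2(C)OCCO2)C(C)(C)CCC1 | intermediate
12 | (3R)-4,4-dimethyl-3-[2-(2-methyl-1,3-dioxolan-2-yl)ethyl]cyclohept-1-en-1-yl trifluoromethanesulfonate | O=S(=O)(OC1=C[C@@H](CCC2(C)OCCO2)C(C)(C)CCC1)C(F)(F)F | intermediate
13 | trimethyl({(3R)-4,4-dimethyl-3-[2-(2-methyl-1,3-dioxolan-2-yl)ethyl]cyclohept-1-en-1-yl}methyl)silane | C[Si](C)(C)CC1=C[C@@H](CCC2(C)OCCO2)C(C)(C)CCC1 | intermediate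
14 | 4-[(1R)-7,7-dimethyl-3-[(trimethylsilyl)methyl]cyclohept-2-en-1-yl]butan-2-one | C[Si](C)(C)CC1=C[C@@H](CCC(C)=O)C(C)(C)CCC1 | intermediate
15 | (1R,3aR,8aS)-1,4,4-trimethyl-8-methylidenedecahydroazulen-1-ol | C=C1CCCC(C)(C)[C@@H]2CC[C@@](C)(O)[C@H]12 | intermediate
16 | methyl (1R,3aR,8aS)-1,4,4-trimethyl-8-methylidenedecahydroazulen-1-yl oxalate | C=C1CCCC(C)(C)[C@@H]2CC[C@@](C)(OC(=O)C(=O)OC)[C@H]12 | intermediate
17 | cesium 2-oxo-2-{[(1R,3aR,8aS)-1,4,4-trimethyl-8-methylidenedecahydroazulen-1-yl]oxy}acetate | C=C1CCCC(C)(C)[C@@H]2CC[C@@](C)(OC(=O)C(=O)[O-])[C@H]12.[Cs+] | intermediate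
18 | (5S)-5-{[(1S,2R,5S)-5-methyl-2-(propan-2-yl)cyclohexyl]oxy}furan-2(5H)-one | O=C1C=C[C@@H](O[C@H]2C[C@@H](C)CC[C@@H]2C(C)C)O1 | starting material
19 | (4R,5S)-4-Az-5-{[(1S,2R,5S)-5-methyl-2-(propan-2-yl)cyclohexyl]oxy}oxolan-2-one | C=C1CCCC(C)(C)[C@@H]2CC[C@@](C)([C@H]3CC(=O)O[C@@H]3O[C@H]4C[C@@H](C)CC[C@@H]4C(C)C)[C@H]12 | intermediate
20 | (2R)-2-Az-butane-1,4-diol | C=C1CCCC(C)(C)[C@@H]2CC[C@@](C)([C@H](CO)CCO)[C@H]12 | intermediate
21 | bromoacetyl bromide | BrCC(Br)=O | starting material
22 | (3R)-3-Az-4-hydroxybutyl 2-bromoacetate | C=C1CCCC(C)(C)[C@@H]2CC[C@@](C)([C@H](CO)CCOC(=O)CBr)[C@H]12 | intermediate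
23 | (3R)-3-Az-4-[(tert-butyldimethylsilyl)oxy]butyl 2-bromoacetate | C=C1CCCC(C)(C)[C@@H]2CC[C@@](C)([C@H](CO[Si](C)(C)C(C)(C)C)CCOC(=O)CBr)[C@H]12 | intermediate
24 | (3R)-3-Az-4-[(tert-butyldimethylsilyl)oxy]butyl 2-diazoacetate | C=C1CCCC(C)(C)[C@@H]2CC[C@@](C)([C@H](CO[Si](C)(C)C(C)(C)C)CCOC(=O)C=[N+]=[N-])[C@H]12 | intermediate
25 | (4R)-4-{(1R)-1-Az-2-[(tert-butyldimethylsilyl)oxy]ethyl}oxolan-2-one | C=C1CCCC(C)(C)[C@@H]2CC[C@@](C)([C@H](CO[Si](C)(C)C(C)(C)C)[C@@H]3COC(=O)C3)[C@H]12 | intermediate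
26 | sodium (4S)-4-{(1R)-1-Az-2-[(tert-butyldimethylsilyl)oxy]ethyl}-4,5-dihydrofuran-2-olate | C=C1CCCC(C)(C)[C@@H]2CC[C@@](C)([C@H](CO[Si](C)(C)C(C)(C)C)[C@@H]3COC(O[Na])=C3)[C@H]12 | intermediate
27 | (3S,4R)-4-{(1R)-1-Az-2-[(tert-butyldimethylsilyl)oxy]ethyl}-3-hydroxyoxolan-2-one | C=C1CCCC(C)(C)[C@@H]2CC[C@@](C)([C@H](CO[Si](C)(C)C(C)(C)C)[C@@H]3COC(=O)[C@H]3O)[C@H]12 | intermediate
28 | (3S,4R)-4-[(1R)-1-Az-2-hydroxyethyl]-3-hydroxyoxolan-2-one | C=C1CCCC(C)(C)[C@@H]2CC[C@@](C)([C@H](CO)[C@@H]3COC(=O)[C@H]3O)[C@H]12 | intermediate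
29 | (3S,4R)-4-[(1R)-2-acetoxy-1-Az-ethyl]-2-oxooxolan-3-yl acetate | C=C1CCCC(C)(C)[C@@H]2CC[C@@](C)([C@H](COC(C)=O)[C@@H]3COC(=O)[C@H]3OC(C)=O)[C@H]12 | target

Total step count: 17
Longest linear sequence: 17 steps (1 → 29); 9, 18 and 21 are purchased and enter directly.

Steps most likely to fail

Step 14. The catalyst and the existing C11 centre may turn out to be a mismatched pair, so that the wrong C12 hydrogen is taken, and insertion at the tertiary C11–H or carbene dimerisation may erode the yield. The fallback sets out from 19 and returns at 25; it builds the lactone by auxiliary-controlled enolate alkylation instead of C–H insertion. Reduction of 19 with NaBH4 in aqueous KOH, then acidification, should release menthol and give (4R)-4-Az-oxolan-2-one F1. Saponification, silylation of the C16 hydroxyl with TBSCl/imidazole and cleavage of the silyl ester with K2CO3 in aqueous methanol should give the silyloxy acid F2. Its pivaloyl mixed anhydride and lithiated (R)-4-benzyloxazolidin-2-one should give the imide F3. NaHMDS and tert-butyl bromoacetate should alkylate C12 on the face away from the benzyl group to give the succinate F4. LiBH4 should remove the auxiliary and free the C13 alcohol as the hydroxy ester F5, and catalytic camphorsulfonic acid in CH2Cl2 should close F5 to 25.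

Step 4. Addition at the neopentyl β-carbon may be slow, and the enantioselectivity with a functionalised Grignard reagent may be insufficient. The fallback sets out from 6 (with Grignard reagent 10) and returns at 12; it introduces the carbon chain first and sets C3a by asymmetric conjugate reduction. Addition of 10 with CeCl3 to ketone 6 and work-up with aqueous oxalic acid (Stork–Danheiser transposition) should give 4,4-dimethyl-3-[2-(2-methyl-1,3-dioxolan-2-yl)ethyl]cyclohept-2-en-1-one F6. Copper hydride reduction with Cu(OAc)2, the enantiomer of DTBM-SEGPHOS that gives the 3R centre, and diethoxymethylsilane should give the silyl enol ether F7. MeLi followed by the pyridyl triflimide of step 4 should convert F7 into 12.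

Step 11. Discrimination between the two primary hydroxyls may be incomplete, giving the regioisomeric ester and the diester. The fallback sets out from 20 and returns at 23; it protects both alcohols and unmasks only the unhindered one. TBSCl and imidazole in DMF should give the bis-silyl ether F8. PPTS in ethanol at 0 °C should remove the less hindered C13 silyl ether and give (3R)-3-Az-4-[(tert-butyldimethylsilyl)oxy]butan-1-ol F9. Bromoacetyl bromide 21 and pyridine should then esterify the only free hydroxyl of F9 and give 23.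

Further compounds
F1 | step 14 | (4R)-4-Az-oxolan-2-one | C=C1CCCC(C)(C)[C@@H]2CC[C@@](C)([C@@H]3COC(=O)C3)[C@H]12
F2 | step 14 | (3R)-3-Az-4-[(tert-butyldimethylsilyl)oxy]butanoic acid | C=C1CCCC(C)(C)[C@@H]2CC[C@@](C)([C@H](CO[Si](C)(C)C(C)(C)C)CC(=O)O)[C@H]12
F3 | step 14 | (4R)-3-{(3R)-3-Az-4-[(tert-butyldimethylsilyl)oxy]butanoyl}-4-benzyl-1,3-oxazolidin-2-one | C=C1CCCC(C)(C)[C@@H]2CC[C@@](C)([C@H](CO[Si](C)(C)C(C)(C)C)CC(=O)N3[C@H](Cc4ccccc4)COC3=O)[C@H]12
F4 | step 14 | tert-butyl (3R,4R)-4-Az-3-{[(4R)-4-benzyl-2-oxo-1,3-oxazolidin-3-yl]carbonyl}-5-[(tert-butyldimethylsilyl)oxy]pentanoate | C=C1CCCC(C)(C)[C@@H]2CC[C@@](C)([C@H](CO[Si](C)(C)C(C)(C)C)[C@@H](CC(=O)OC(C)(C)C)C(=O)N3[C@H](Cc4ccccc4)COC3=O)[C@H]12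
F5 | step 14 | tert-butyl (3R,4R)-4-Az-5-[(tert-butyldimethylsilyl)oxy]-3-(hydroxymethyl)pentanoate | C=C1CCCC(C)(C)[C@@H]2CC[C@@](C)([C@H](CO[Si](C)(C)C(C)(C)C)[C@@H](CC(=O)OC(C)(C)C)CO)[C@H]12
F6 | step 4 | 4,4-dimethyl-3-[2-(2-methyl-1,3-dioxolan-2-yl)ethyl]cyclohept-2-en-1-one | O=C1C=C(CCC2(C)OCCO2)C(C)(C)CCC1
F7 | step 4 | diethoxy(methyl){[(3R)-4,4-dimethyl-3-[2-(2-methyl-1,3-dioxolan-2-yl)ethyl]cyclohept-1-en-1-yl]oxy}silane | CCO[Si](C)(OCC)OC1=C[C@@H](CCC2(C)OCCO2)C(C)(C)CCC1
F8 | step 11 | (2R)-2-Az-1,4-bis[(tert-butyldimethylsilyl)oxy]butane | C=C1CCCC(C)(C)[C@@H]2CC[C@@](C)([C@H](CO[Si](C)(C)C(C)(C)C)CCO[Si](C)(C)C(C)(C)C)[C@H]12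
F9 | step 11 | (3R)-3-Az-4-[(tert-butyldimethylsilyl)oxy]butan-1-ol | C=C1CCCC(C)(C)[C@@H]2CC[C@@](C)([C@H](CO[Si](C)(C)C(C)(C)C)CCO)[C@H]12
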